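The upper pyran ring is disconnected at O-1–C-2. Because C-4 of that ring carries two electron-rich aryl groups (ring A and ring D of the lower flavan) and C-2 carries ring B, the C-2/C-3/C-4 chain is a latent 1,1,3-triarylallyl cation. The precursor is therefore an open-chain tertiary allylic alcohol, made by adding the lithiated lower flavan to a 2'-hydroxychalcone. A chiral Brønsted acid dehydrates it to a vinylogous o-quinone methide of ring A, whose oxa-6π closure forms the ring and sets C-2; the C-3=C-4 alkene left behind then takes up H and OH trans to the C-2 aryl in a single hydroboration. Both flavan units derive from one chalcone.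

Key step: step 8

Assumption: NTPA denotes 3,3'-bis(9-phenanthryl)-1,1'-binaphthalene-2,2'-diyl N-(trifluoromethylsulfonyl)phosphoramide. In each of steps 3 and 8, the enantiomer of the acid is chosen so that the (2S)-chromene (C-2 aryl on the α face) is formed.

**Step 1**
Reactants: 1 1-[4-(benzyloxy)-2-hydroxyphenyl]ethan-1-one; 2 3,4-bis(benzyloxy)benzaldehyde
Product: 4 (E)-2'-hydroxy-4'-benzyloxy-3,4-bis(benzyloxy)chalcone, via aldol adduct 3 (not isolated)
Conditions: KOH (3 equiv), EtOH/THF/H2O, 0 °C to rt; then aq. HCl to pH 6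
Reagents that add atoms: none
Why: Claisen–Schmidt condensation, in which the acetophenone enolate adds to the non-enolisable aldehyde and aldol 3 loses water by E1cB elimination to the conjugated (E)-enone, while the phenoxide formed under excess base does not close to the flavanone at room temperature.

**Step 2**
Reactants: 4 (E)-2'-hydroxy-4'-benzyloxy-3,4-bis(benzyloxy)chalcone
Product: 5 (E)-1-[4-(benzyloxy)-2-hydroxyphenyl]-3-[3,4-bis(benzyloxy)phenyl]prop-2-en-1-ol (racemic)
Conditions: NaBH4, CeCl3·7H2O, MeOH/THF, −20 °C; pH 7 phosphate buffer work-up, crude product used at once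
Reagents that add atoms: none
Why: Luche reduction, in which the oxophilic cerium salt directs hydride to the carbonyl carbon (1,2-reduction) and leaves the styryl double bond intact; the new carbinol centre is racemic and is erased in step 3.

**Step 3**
Reactants: 5 (E)-1-[4-(benzyloxy)-2-hydroxyphenyl]-3-[3,4-bis(benzyloxy)phenyl]prop-2-en-1-ol (racemic)
Product: 7 (2S)-7-(benzyloxy)-2-[3,4-bis(benzyloxy)phenyl]-2H-chromene, via o-quinone methide 6 (not isolated)
Conditions: NTPA (5 mol%, enantiomer chosen for the 2S configuration), toluene, 4 Å MS, −60 °C; Et3N quench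
Reagents that add atoms: none
Why: Asymmetric Brønsted acid-catalysed intramolecular allylic substitution of a 2-(1-hydroxyallyl)phenol, in which dehydration gives o-quinone methide 6 as its ion pair with the chiral phosphoramide anion and oxa-6π closure of the phenol oxygen onto the styryl terminus forms the chromene with C-2 set by the chiral anion.

**Step 4**
Reactants: 7 (2S)-7-(benzyloxy)-2-[3,4-bis(benzyloxy)phenyl]-2H-chromene
Product: 8 (2R,3S,4S)-7-(benzyloxy)-2-[3,4-bis(benzyloxy)phenyl]chromane-3,4-diol (2,3-trans-3,4-cis)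
Conditions: OsO4 (2 mol%), NMO, acetone/H2O, 0 °C to rt
Reagents that add atoms: osmium tetroxide, O=[Os](=O)(=O)=O; N-methylmorpholine N-oxide, C[N+]1([O-])CCOCC1; water, O
Why: Catalytic OsO4/NMO syn-dihydroxylation of the flav-3-ene, in which both oxygens are delivered to the face opposite the C-2 aryl group, so that C-3 and C-4 are set as the 2,3-trans-3,4-cis diol by substrate control.

**Step 5**
Reactants: 8 (2R,3S,4S)-7-(benzyloxy)-2-[3,4-bis(benzyloxy)phenyl]chromane-3,4-diol
Product: 9 (2R,3S,4S)-3,4,7-tris(benzyloxy)-2-[3,4-bis(benzyloxy)phenyl]chromane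
Conditions: NaH, BnBr, Bu4NI (cat.), DMF, 0 °C to rt
Reagents that add atoms: benzyl bromide, BrCc1ccccc1
Why: Williamson etherification of both secondary alkoxides, which touches no stereocentre and gives a diol protection that withstands the aryllithium and the acid of later steps and leaves together with the phenol benzyl ethers at the end.

**Step 6**
Reactants: 9 (2R,3S,4S)-3,4,7-tris(benzyloxy)-2-[3,4-bis(benzyloxy)phenyl]chromane
Product: 10 (2R,3S,4S)-3,4,7-tris(benzyloxy)-2-[3,4-bis(benzyloxy)phenyl]-6-bromochromane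
Conditions: NBS (1.0 equiv), CH2Cl2, −40 to 0 °C, dark
Reagents that add atoms: N-bromosuccinimide, O=C1CCC(=O)N1Br
Why: Electrophilic aromatic bromination at C-6, which is ortho to the 7-benzyloxy group and para to O-1 and so is the most activated open position, while C-8 is flanked by two oxygens and the catechol ring is activated by only one oxygen per position.

**Step 7**
Reactants: 10 (2R,3S,4S)-3,4,7-tris(benzyloxy)-2-[3,4-bis(benzyloxy)phenyl]-6-bromochromane; 4 (E)-2'-hydroxy-4'-benzyloxy-3,4-bis(benzyloxy)chalcone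
Product: 13 triaryl allylic carbinol (both C-1 epimers), via aryllithium 11 (not isolated), via lithium phenoxide 12 (not isolated)
Conditions: 10, t-BuLi (2.0 equiv), THF, −78 °C; separately 4 (1.3 equiv), LiN(SiMe3)2 (1.3 equiv), THF, −78 °C; combine, −78 to −20 °C; H2O/aq. NaHCO3, crude product kept basic
Reagents that add atoms: none
Why: Bromine–lithium exchange followed by 1,2-addition of the aryllithium to the lithium-chelated ketone of the pre-formed phenoxide (lithiated benzylated flavans are known to add to ketones, and the electron-rich styryl terminus disfavours conjugate addition); the new carbinol centre forms unselectively and is erased in step 8.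

**Step 8**
Reactants: 13 triaryl allylic carbinol (both C-1 epimers)
Product: 15 (2S)-4-aryl-2H-chromene carrying the lower flavan at C-4, via o-quinone methide 14 (not isolated)
Conditions: NTPA (10 mol%, enantiomer chosen for the 2S configuration of the chromene), toluene, 4 Å MS, −78 °C; Et3N quench at −78 °C
Reagents that add atoms: none
Why: The strong chiral acid ionises the tertiary, doubly benzylic allylic alcohol to a contact ion pair that is the protonated form of vinylogous o-quinone methide 14, and the ring A oxygen then bonds to C-2; the closest known reaction type is the chiral N-triflylphosphoramide-catalysed intramolecular allylic substitution of 2-(1-hydroxy-1,3-diarylallyl)phenols to 2,4-diaryl-2H-chromenes. The ring closes in a 6-endo sense at the allyl terminus, which is equivalent to a thermal disrotatory oxa-6π electrocyclisation of 14. The only new stereocentre, C-2, is set by the chiral counter-anion, which shields one face of the styryl terminus; both carbinol epimers converge because C-1 becomes planar, and the stereocentres of the lower flavan are too remote to compete with catalyst control. The step needs closure through O-1 only, and this is secured because the competing ortho oxygen on ring D is benzylated, so the isomeric pyran through ring D cannot form. Re-ionisation of the electron-rich product, which would epimerise C-2, is held back by the low temperature and the amine quench.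

**Step 9**
Reactants: 15 (2S)-4-aryl-2H-chromene carrying the lower flavan at C-4
Product: 17 octa-O-benzyl biflavanoid with free upper 3-OH (upper ring 2,3-trans-3,4-trans), via organoborane 16 (not isolated)
Conditions: BH3·THF (3 equiv), THF, 0 °C to rt; then aq. NaOH, H2O2 (30%), 0 °C
Reagents that add atoms: hydrogen peroxide, OO (oxygen at C-3); borane as its THF complex, B (boron in 16 only, hydrogen at C-4 of 17)
Why: Hydroboration–oxidation, in which boron goes to C-3 (the less substituted carbon, leaving positive charge on the diaryl-substituted C-4) and adds syn with hydrogen from the face opposite the C-2 aryl, so that after oxidation with retention the 3-OH is trans to ring B and the ring D aryl at C-4 is trans to the 3-OH.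

**Step 10**
Reactants: 17 octa-O-benzyl biflavanoid with free upper 3-OH
Product: 18 CNP0280090.4
Conditions: H2 (1 atm), Pd(OH)2/C, THF/MeOH (1:1), rt, stopped at full conversion; filtration under argon
Reagents that add atoms: none
Why: Hydrogenolysis of the eight benzyl ethers at their unhindered PhCH2–O bonds, whereas the ring benzylic C–O bonds (C-2–O-1 of both units and C-4–O of the lower unit) are secondary, hindered and β-oxygenated and are expected to cleave far more slowly under neutral conditions.

**Compound list**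

1 | 1-[4-(benzyloxy)-2-hydroxyphenyl]ethan-1-one | CC(=O)c1ccc(OCc2ccccc2)cc1O | starting material
2 | 3,4-bis(benzyloxy)benzaldehyde | O=Cc1ccc(OCc2ccccc2)c(OCc2ccccc2)c1 | starting material
3 | aldol adduct, 1-[4-(benzyloxy)-2-hydroxyphenyl]-3-[3,4-bis(benzyloxy)phenyl]-3-hydroxypropan-1-one (racemic) | O=C(CC(O)c1ccc(OCc2ccccc2)c(OCc2ccccc2)c1)c1ccc(OCc2ccccc2)cc1O | intermediate (not isolated)
4 | (E)-1-[4-(benzyloxy)-2-hydroxyphenyl]-3-[3,4-bis(benzyloxy)phenyl]prop-2-en-1-one (chalcone) | O=C(/C=C/c1ccc(OCc2ccccc2)c(OCc2ccccc2)c1)c1ccc(OCc2ccccc2)cc1O | intermediate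
5 | (E)-1-[4-(benzyloxy)-2-hydroxyphenyl]-3-[3,4-bis(benzyloxy)phenyl]prop-2-en-1-ol (racemic, carbinol centre undefined) | OC(/C=C/c1ccc(OCc2ccccc2)c(OCc2ccccc2)c1)c1ccc(OCc2ccccc2)cc1O | intermediate
6 | o-quinone methide, (6Z)-3-(benzyloxy)-6-[(2E)-3-[3,4-bis(benzyloxy)phenyl]prop-2-en-1-ylidene]cyclohexa-2,4-dien-1-one (styryl chain on the side of the ring carbonyl) | O=C1C=C(OCc2ccccc2)C=C/C1=C/C=C/c1ccc(OCc2ccccc2)c(OCc2ccccc2)c1 | intermediate (not isolated)
7 | (2S)-7-(benzyloxy)-2-[3,4-bis(benzyloxy)phenyl]-2H-chromene | c1cc2c(cc1OCc1ccccc1)O[C@H](c1ccc(OCc3ccccc3)c(OCc3ccccc3)c1)C=C2 | intermediate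
8 | (2R,3S,4S)-7-(benzyloxy)-2-[3,4-bis(benzyloxy)phenyl]chromane-3,4-diol (2,3-trans-3,4-cis) | c1cc2c(cc1OCc1ccccc1)O[C@H](c1ccc(OCc3ccccc3)c(OCc3ccccc3)c1)[C@@H](O)[C@H]2O | intermediate
9 | (2R,3S,4S)-3,4,7-tris(benzyloxy)-2-[3,4-bis(benzyloxy)phenyl]chromane | c1cc2c(cc1OCc1ccccc1)O[C@H](c1ccc(OCc3ccccc3)c(OCc3ccccc3)c1)[C@@H](OCc1ccccc1)[C@H]2OCc1ccccc1 | intermediate
10 | (2R,3S,4S)-3,4,7-tris(benzyloxy)-2-[3,4-bis(benzyloxy)phenyl]-6-bromochromane | Brc1cc2c(cc1OCc1ccccc1)O[C@H](c1ccc(OCc3ccccc3)c(OCc3ccccc3)c1)[C@@H](OCc1ccccc1)[C@H]2OCc1ccccc1 | intermediate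
11 | aryllithium, 6-lithio derivative of 9 | [Li]c1cc2c(cc1OCc1ccccc1)O[C@H](c1ccc(OCc3ccccc3)c(OCc3ccccc3)c1)[C@@H](OCc1ccccc1)[C@H]2OCc1ccccc1 | intermediate (not isolated)
12 | lithium phenoxide of chalcone 4 | [Li+].[O-]c1cc(OCc2ccccc2)ccc1C(=O)/C=C/c1ccc(OCc2ccccc2)c(OCc2ccccc2)c1 | intermediate (not isolated)
13 | (E)-1-[4-(benzyloxy)-2-hydroxyphenyl]-3-[3,4-bis(benzyloxy)phenyl]-1-[(2R,3S,4S)-3,4,7-tris(benzyloxy)-2-[3,4-bis(benzyloxy)phenyl]chroman-6-yl]prop-2-en-1-ol (both C-1 epimers, centre undefined and erased in step 8) | OC(/C=C/c1ccc(OCc2ccccc2)c(OCc2ccccc2)c1)(c1ccc(OCc2ccccc2)cc1O)c1cc2c(cc1OCc1ccccc1)O[C@H](c1ccc(OCc3ccccc3)c(OCc3ccccc3)c1)[C@@H](OCc1ccccc1)[C@H]2OCc1ccccc1 | intermediate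
14 | vinylogous o-quinone methide, (6E)-3-(benzyloxy)-6-[(2E)-3-[3,4-bis(benzyloxy)phenyl]-1-(lower flavan-6-yl)prop-2-en-1-ylidene]cyclohexa-2,4-dien-1-one (styryl chain on the side of the ring carbonyl) | O=C1C=C(OCc2ccccc2)C=C/C1=C(/C=C/c1ccc(OCc2ccccc2)c(OCc2ccccc2)c1)c1cc2c(cc1OCc1ccccc1)O[C@H](c1ccc(OCc3ccccc3)c(OCc3ccccc3)c1)[C@@H](OCc1ccccc1)[C@H]2OCc1ccccc1 | intermediate (not isolated)
15 | (2S)-7-(benzyloxy)-2-[3,4-bis(benzyloxy)phenyl]-4-[(2R,3S,4S)-3,4,7-tris(benzyloxy)-2-[3,4-bis(benzyloxy)phenyl]chroman-6-yl]-2H-chromene | C(c1ccccc1)Oc1ccc2c(c1)O[C@H](c1ccc(OCc3ccccc3)c(OCc3ccccc3)c1)C=C2c1cc2c(cc1OCc1ccccc1)O[C@H](c1ccc(OCc3ccccc3)c(OCc3ccccc3)c1)[C@@H](OCc1ccccc1)[C@H]2OCc1ccccc1 | intermediate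
16 | C-3 alkylborane of 15 (BH2 at C-3 and new H at C-4 both on the face opposite the C-2 aryl; drawn as the monoalkylborane) | C(c1ccccc1)Oc1ccc2c(c1)O[C@H](c1ccc(OCc3ccccc3)c(OCc3ccccc3)c1)[C@@H](B)[C@@H]2c1cc2c(cc1OCc1ccccc1)O[C@H](c1ccc(OCc3ccccc3)c(OCc3ccccc3)c1)[C@@H](OCc1ccccc1)[C@H]2OCc1ccccc1 | intermediate (not isolated)
17 | (2R,3S,4S)-7-(benzyloxy)-2-[3,4-bis(benzyloxy)phenyl]-4-[(2R,3S,4S)-3,4,7-tris(benzyloxy)-2-[3,4-bis(benzyloxy)phenyl]chroman-6-yl]chroman-3-ol (upper ring 2,3-trans-3,4-trans) | C(c1ccccc1)Oc1ccc2c(c1)O[C@H](c1ccc(OCc3ccccc3)c(OCc3ccccc3)c1)[C@@H](O)[C@@H]2c1cc2c(cc1OCc1ccccc1)O[C@H](c1ccc(OCc3ccccc3)c(OCc3ccccc3)c1)[C@@H](OCc1ccccc1)[C@H]2OCc1ccccc1 | intermediate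
18 | CNP0280090.4, (2R,3S,4S)-2-(3,4-dihydroxyphenyl)-6-[(2R,3S,4R)-2-(3,4-dihydroxyphenyl)-3,7-dihydroxychroman-4-yl]chromane-3,4,7-triol | Oc1ccc2c(c1)O[C@H](c1ccc(O)c(O)c1)[C@@H](O)[C@@H]2c1cc2c(cc1O)O[C@H](c1ccc(O)c(O)c1)[C@@H](O)[C@H]2O | target

**Step count and risks**

Total steps: 10. Longest linear sequence: 10 steps (1 and 2 to 18; chalcone 4 enters twice, in step 2 and in step 7).

The three steps most likely to fail:

Step 8. The chiral anion may discriminate poorly between the two faces of the allyl terminus in so large an ion pair, and the very electron-rich chromene may re-ionise at C-2–O-1 and epimerise. The fallback sets out from 13 and comes back at 15. Carbinol 13 is cyclised without asymmetric induction by an achiral acid (diphenyl phosphate, 10 mol%, CH2Cl2, −40 °C), which gives 15 together with the (2R)-epimer of the chromene F1. Because the lower flavan is homochiral, the two are diastereomers and are separated by chromatography. F1 is returned to the same acid, where ring opening to 14 and reclosure regenerate the mixture, so the material is funnelled to 15.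

Step 9. Borane may add slowly to the hindered triaryl-substituted alkene, or from the face of the C-2 aryl, or with boron at C-4. The fallback sets out from 15 and comes back at 17. Syn-dihydroxylation with OsO4 (cat.)/NMO in acetone/H2O, anti to the C-2 aryl, gives the upper 3,4-cis-diol F2, in which the C-3 oxygen already has the required configuration. Ionic hydrogenation (Et3SiH, CF3CO2H, CH2Cl2, −78 °C) then removes the tertiary, doubly benzylic 4-hydroxyl through the C-4 cation. Axial hydride delivery places the ring D aryl equatorial, cis to the C-2 aryl and trans to the 3-OH, which is 17.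

Step 7. The hindered aryllithium may add sluggishly or in conjugate fashion to the phenoxide-deactivated enone, or be consumed by proton transfer. The fallback sets out from 4 (with bromide 10) and comes back at 13. The phenol of 4 is silylated (t-BuMe2SiCl, imidazole, DMF, rt) to the chalcone silyl ether F3, whose ketone is a neutral, more electrophilic acceptor. Aryllithium 11, generated from 10 as before, is added at −78 °C to give the silyl-protected carbinol F4. Bu4NF in THF at 0 °C, which is basic and does not ionise the carbinol, frees the phenol and returns 13.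

**Further compounds**

F1 | step 8 | (2R)-7-(benzyloxy)-2-[3,4-bis(benzyloxy)phenyl]-4-[(2R,3S,4S)-3,4,7-tris(benzyloxy)-2-[3,4-bis(benzyloxy)phenyl]chroman-6-yl]-2H-chromene (C-2 epimer of 15) | C(c1ccccc1)Oc1ccc2c(c1)O[C@@H](c1ccc(OCc3ccccc3)c(OCc3ccccc3)c1)C=C2c1cc2c(cc1OCc1ccccc1)O[C@H](c1ccc(OCc3ccccc3)c(OCc3ccccc3)c1)[C@@H](OCc1ccccc1)[C@H]2OCc1ccccc1
F2 | step 9 | upper 3,4-cis-diol of 15 (3-OH and 4-OH on the face opposite the C-2 aryl, ring D aryl at C-4 on the face of the C-2 aryl) | C(c1ccccc1)Oc1ccc2c(c1)O[C@H](c1ccc(OCc3ccccc3)c(OCc3ccccc3)c1)[C@@H](O)[C@]2(O)c1cc2c(cc1OCc1ccccc1)O[C@H](c1ccc(OCc3ccccc3)c(OCc3ccccc3)c1)[C@@H](OCc1ccccc1)[C@H]2OCc1ccccc1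
F3 | step 7 | (E)-1-[4-(benzyloxy)-2-(tert-butyldimethylsilyloxy)phenyl]-3-[3,4-bis(benzyloxy)phenyl]prop-2-en-1-one | O=C(/C=C/c1ccc(OCc2ccccc2)c(OCc2ccccc2)c1)c1ccc(OCc2ccccc2)cc1O[Si](C)(C)C(C)(C)C
F4 | step 7 | O-silyl derivative of carbinol 13 (tert-butyldimethylsilyl on the ring A phenol oxygen, both C-1 epimers) | OC(/C=C/c1ccc(OCc2ccccc2)c(OCc2ccccc2)c1)(c1ccc(OCc2ccccc2)cc1O[Si](C)(C)C(C)(C)C)c1cc2c(cc1OCc1ccccc1)O[C@H](c1ccc(OCc3ccccc3)c(OCc3ccccc3)c1)[C@@H](OCc1ccccc1)[C@H]2OCc1ccccc1
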